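**Retrosynthetic overview**

1. Plakortolide K ⇐ diimide saturation and cross-metathesis of a 3-allyl peroxide; the quaternary peroxide carbon ⇐ allylsilane addition to the peroxycarbenium ion of a lactone-fused 1,2-dioxan-3-ol.
2. 1,2-Dioxan-3-ol ⇐ insertion of O2 into one C–C bond of a lactone-fused tertiary cyclobutanol (four-membered carbocycle → six-membered peroxide; both peroxide oxygens come from O2).
3. Cyclobutanol ⇐ MeMgBr + cyclobutanone ⇐ dichloroketene [2+2] on the enol-lactone C=C of α-angelica lactone, which brings the lactone, the ring-fusion methyl group and its C–O bond.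
4. Ring order: γ-lactone (bought) → cyclobutane (step 1) → 1,2-dioxane (step 4); the enantiomers are separated at the allyl peroxide (step 7).
5. Enabling feature: in the 2-oxabicyclo[3.2.0]heptan-3-one the tertiary carbinol C6 lies in the strained four-membered ring next to the ring-fusion CH (C5); an oxygen radical on C6 breaks the C5–C6 bond to leave a methyl ketone at C6 and a radical at C5, and O2 bridges these two carbons.

Key step: step 4

Remark: locants follow the compound names (2-oxabicyclo[3.2.0]heptane for the carbocycles; furo[3,2-c][1,2]dioxine for the peroxides, with O1–O2 the peroxide, C3 the quaternary peroxide carbon, C4a/C7a the ring fusion).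

Remark: the tertiary cyclobutanol of step 3 is the mirror image of its own acyl-migration isomer (its seco dihydroxy acid is meso, if methyl enters exo as expected), so it can racemise under base or acid; the series is therefore carried racemic and resolved at the allyl peroxide, where no such pathway exists.

Remark: 11-bromoundec-1-ene, the Grignard reagents, allyltrimethylsilane and potassium azodicarboxylate are taken as commercial.

**Step 1**
Reactants: 1 α-angelica lactone (5-methylfuran-2(3H)-one); 2 trichloroacetyl chloride
Product: 3 rac-(1S,5R)-7,7-dichloro-1-methyl-2-oxabicyclo[3.2.0]heptane-3,6-dione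
Conditions: Cl3CCOCl, Zn(Cu), POCl3, Et2O, 25–35 °C
Reagents that add atoms: trichloroacetyl chloride, ClC(Cl)(Cl)C(Cl)=O (delivers dichloroketene, ClC(Cl)=C=O, in the flask)
Why: Thermal ketene–alkene [2+2] cycloaddition of dichloroketene with the electron-rich enol-ester C=C, in which the ketene carbonyl carbon bonds to the unsubstituted enol carbon and CCl2 to the oxygen-bearing carbon, and suprafacial addition to the ring alkene fixes the cis ring fusion (racemic).

**Step 2**
Reactants: 3 rac-(1S,5R)-7,7-dichloro-1-methyl-2-oxabicyclo[3.2.0]heptane-3,6-dione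
Product: 4 rac-(1R,5R)-1-methyl-2-oxabicyclo[3.2.0]heptane-3,6-dione
Conditions: Zn dust, AcOH, 25 °C
Reagents that add atoms: none
Why: Reductive dechlorination of an α,α-dichlorocyclobutanone by zinc in acetic acid (zinc enolate, then protonation) should leave the lactone and both stereocentres untouched.

**Step 3**
Reactants: 4 rac-(1R,5R)-1-methyl-2-oxabicyclo[3.2.0]heptane-3,6-dione; 5 methylmagnesium bromide
Product: 6 rac-(1R,5S,6S)-6-hydroxy-1,6-dimethyl-2-oxabicyclo[3.2.0]heptan-3-one
Conditions: MeMgBr (1.1 equiv), THF, −78 °C; then AcOH, −78 °C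
Reagents that add atoms: methylmagnesium bromide, C[Mg]Br
Why: Grignard 1,2-addition should be selective for the strained, far more electrophilic cyclobutanone over the γ-lactone at −78 °C, with attack on the convex (exo) face so that OH ends cis to the lactone ring; this carbinol centre is erased in step 4.

**Step 4**
Reactants: 6 rac-(1R,5S,6S)-6-hydroxy-1,6-dimethyl-2-oxabicyclo[3.2.0]heptan-3-one; 7 dioxygen
Product: 9 rac-(4aR,7aR)-3-hydroxy-3,4a-dimethyltetrahydro-3H-furo[3,2-c][1,2]dioxin-6(4H)-one (anomeric mixture at C3), via hydroperoxy ketone 8 (not isolated)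
Conditions: Co(acac)2 (20 mol %), O2 (1 atm), MeCN, 25–40 °C
Reagents that add atoms: dioxygen, O=O
Why: Co(II)/O2 should convert the tertiary cyclobutanol into its alkoxy radical, which undergoes strain-driven β-scission of the C5–C6 bond (secondary ring-fusion radical rather than the primary C7 radical); the C5 radical captures O2, the peroxyl radical is reduced to hydroperoxide 8, and its OOH adds 6-exo-trig to the liberated methyl ketone to close the 1,2-dioxane as a hemiperketal. The closest known reaction type is the Co(acac)2/O2 oxidative ring expansion of cyclobutanols to 1,2-dioxan-3-ols. C7a is created when O2 adds to a planar lactone-ring radical, a capture expected to show little facial preference, so the ring-fusion configuration is secured by the closure and not by the capture: only the hydroperoxide cis to the 2-oxopropyl arm can reach the ketone and it gives the cis-fused bicycle, whereas the epimeric hydroperoxide cannot close without trans-fusion strain and is removed by chromatography at a cost in yield. C4a is carried unchanged from 6, and the hemiketal carbon C3 forms as an anomeric mixture that does not matter because it is ionised in step 6. The selectivities needed are C5–C6 over C6–C7 cleavage and survival of the base-labile β-peroxy lactone, secured by the higher substitution of C5 and by the neutral, near-ambient conditions.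

**Step 5**
Reactants: 9 rac-(4aR,7aR)-3-hydroxy-3,4a-dimethyltetrahydro-3H-furo[3,2-c][1,2]dioxin-6(4H)-one; 10 acetic anhydride
Product: 11 rac-(4aR,7aR)-3,4a-dimethyl-6-oxohexahydro-3H-furo[3,2-c][1,2]dioxin-3-yl acetate (anomeric mixture at C3)
Conditions: Ac2O, pyridine, DMAP (cat.), CH2Cl2, 0 °C
Reagents that add atoms: acetic anhydride, CC(=O)OC(C)=O
Why: DMAP-catalysed acylation of the tertiary hemiperketal hydroxyl should lock the ring form and provide the leaving group for ionisation without touching the ring-fusion centres.

**Step 6**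
Reactants: 11 rac-(4aR,7aR)-3,4a-dimethyl-6-oxohexahydro-3H-furo[3,2-c][1,2]dioxin-3-yl acetate; 12 allyltrimethylsilane
Product: 14 rac-(3S,4aR,7aR)-3,4a-dimethyl-3-(prop-2-en-1-yl)tetrahydro-3H-furo[3,2-c][1,2]dioxin-6(4H)-one, via peroxycarbenium ion 13 (not isolated)
Conditions: allylSiMe3, TMSOTf (cat.), CH2Cl2, −78 °C
Reagents that add atoms: allyltrimethylsilane, C=CC[Si](C)(C)C
Why: Hosomi–Sakurai allylation of the peroxycarbenium ion 13: the ion should adopt the half-chair with the 4a-methyl group and C7 pseudo-equatorial and the lactone oxygen pseudo-axial, and chair-like axial attack on C3 then occurs on the face of the lactone oxygen (the other half-chair would force a 1,3-diaxial methyl/allyl contact), which places allyl cis to O5 and C7 and sets C3 as S relative to 4aR,7aR.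

**Step 7**
Reactants: 14 rac-(3S,4aR,7aR)-3,4a-dimethyl-3-(prop-2-en-1-yl)tetrahydro-3H-furo[3,2-c][1,2]dioxin-6(4H)-one
Product: 15 (3S,4aR,7aR)-3,4a-dimethyl-3-(prop-2-en-1-yl)tetrahydro-3H-furo[3,2-c][1,2]dioxin-6(4H)-one (single enantiomer)
Conditions: preparative SFC, chiral stationary phase (amylose tris(3,5-dimethylphenylcarbamate)), CO2/iPrOH
Reagents that add atoms: none
Why: Chromatographic resolution on a chiral stationary phase separates the enantiomers when all three stereocentres are in place and configurationally stable, and so fixes the absolute configuration for the rest of the route; the wanted enantiomer is to be identified by anomalous-dispersion X-ray analysis or by correlation of the final product with the natural material.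

**Step 8**
Reactants: 16 11-bromoundec-1-ene; 17 phenylmagnesium bromide
Product: 18 undec-10-en-1-ylbenzene
Conditions: PhMgBr, Li2CuCl4 (cat.), THF, 0 °C
Reagents that add atoms: phenylmagnesium bromide, Br[Mg]c1ccccc1
Why: Copper-catalysed Grignard–alkyl bromide cross-coupling should join the aryl group to the primary sp3 carbon without touching the terminal alkene.

**Step 9**
Reactants: 15 (3S,4aR,7aR)-3,4a-dimethyl-3-(prop-2-en-1-yl)tetrahydro-3H-furo[3,2-c][1,2]dioxin-6(4H)-one; 18 undec-10-en-1-ylbenzene
Product: 19 (3S,4aR,7aR)-3,4a-dimethyl-3-[(2E)-12-phenyldodec-2-en-1-yl]tetrahydro-3H-furo[3,2-c][1,2]dioxin-6(4H)-one (E/Z mixture acceptable)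
Conditions: Grubbs II (5 mol %), 18 (4 equiv), CH2Cl2, 40 °C
Reagents that add atoms: undec-10-en-1-ylbenzene, C=CCCCCCCCCCc1ccccc1
Why: Ruthenium-catalysed olefin cross-metathesis of two terminal alkenes with the cheap partner in excess should tolerate the dialkyl peroxide and the lactone, and the alkene geometry is irrelevant because the double bond is saturated next.

**Step 10**
Reactants: 19 (3S,4aR,7aR)-3,4a-dimethyl-3-[(2E)-12-phenyldodec-2-en-1-yl]tetrahydro-3H-furo[3,2-c][1,2]dioxin-6(4H)-one
Product: 20 plakortolide K, (3S,4aR,7aR)-3,4a-dimethyl-3-(12-phenyldodecyl)tetrahydro-3H-furo[3,2-c][1,2]dioxin-6(4H)-one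
Conditions: KO2CN=NCO2K, AcOH, MeOH/CH2Cl2, 0 → 25 °C
Reagents that add atoms: none
Why: Diimide reduction (diimide from potassium azodicarboxylate and acetic acid) transfers H2 concertedly to the isolated C=C and should leave the O–O bond and the lactone intact, which catalytic hydrogenation would not; no stereocentre is touched.

**Compound list**

1 | α-angelica lactone (5-methylfuran-2(3H)-one) | CC1=CCC(=O)O1 | starting material
2 | trichloroacetyl chloride | ClC(Cl)(Cl)C(Cl)=O | starting material
3 | rac-(1S,5R)-7,7-dichloro-1-methyl-2-oxabicyclo[3.2.0]heptane-3,6-dione (racemate, one enantiomer drawn) | O=C1C(Cl)(Cl)[C@@]2(C)OC(=O)C[C@H]21 | intermediate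
4 | rac-(1R,5R)-1-methyl-2-oxabicyclo[3.2.0]heptane-3,6-dione (racemate, one enantiomer drawn) | O=C1C[C@@]2(C)OC(=O)C[C@H]21 | intermediate
5 | methylmagnesium bromide | C[Mg]Br | starting material
6 | rac-(1R,5S,6S)-6-hydroxy-1,6-dimethyl-2-oxabicyclo[3.2.0]heptan-3-one (racemate, one enantiomer drawn) | C[C@]1(O)C[C@@]2(C)OC(=O)C[C@H]21 | intermediate
7 | dioxygen | O=O | starting material
8 | rac-(4R,5R)-4-hydroperoxy-5-methyl-5-(2-oxopropyl)dihydrofuran-2(3H)-one (hydroperoxy ketone; racemate, one enantiomer drawn) | CC(=O)C[C@@]1(C)OC(=O)C[C@H]1OO | intermediate (not isolated)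
9 | rac-(4aR,7aR)-3-hydroxy-3,4a-dimethyltetrahydro-3H-furo[3,2-c][1,2]dioxin-6(4H)-one (racemate, anomers at C3) | CC1(O)C[C@@]2(C)OC(=O)C[C@H]2OO1 | intermediate
10 | acetic anhydride | CC(=O)OC(C)=O | starting material
11 | rac-(4aR,7aR)-3,4a-dimethyl-6-oxohexahydro-3H-furo[3,2-c][1,2]dioxin-3-yl acetate (racemate, anomers at C3) | CC(=O)OC1(C)C[C@@]2(C)OC(=O)C[C@H]2OO1 | intermediate
12 | allyltrimethylsilane | C=CC[Si](C)(C)C | starting material
13 | rac-(4aR,7aR)-3,4a-dimethyl-6-oxohexahydrofuro[3,2-c][1,2]dioxin-3-ylium (peroxycarbenium ion, as triflate) | C[C+]1C[C@@]2(C)OC(=O)C[C@H]2OO1 | intermediate (not isolated)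
14 | rac-(3S,4aR,7aR)-3,4a-dimethyl-3-(prop-2-en-1-yl)tetrahydro-3H-furo[3,2-c][1,2]dioxin-6(4H)-one (racemate, one enantiomer drawn) | C[C@]1(CC=C)C[C@@]2(C)OC(=O)C[C@H]2OO1 | intermediate
15 | (3S,4aR,7aR)-3,4a-dimethyl-3-(prop-2-en-1-yl)tetrahydro-3H-furo[3,2-c][1,2]dioxin-6(4H)-one (single enantiomer) | C[C@]1(CC=C)C[C@@]2(C)OC(=O)C[C@H]2OO1 | intermediate
16 | 11-bromoundec-1-ene | C=CCCCCCCCCCBr | starting material
17 | phenylmagnesium bromide | Br[Mg]c1ccccc1 | starting material
18 | undec-10-en-1-ylbenzene | C=CCCCCCCCCCc1ccccc1 | intermediate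
19 | (3S,4aR,7aR)-3,4a-dimethyl-3-[(2E)-12-phenyldodec-2-en-1-yl]tetrahydro-3H-furo[3,2-c][1,2]dioxin-6(4H)-one | C[C@]1(C/C=C/CCCCCCCCCc2ccccc2)C[C@@]2(C)OC(=O)C[C@H]2OO1 | intermediate
20 | plakortolide K, (3S,4aR,7aR)-3,4a-dimethyl-3-(12-phenyldodecyl)tetrahydro-3H-furo[3,2-c][1,2]dioxin-6(4H)-one | C[C@]1(CCCCCCCCCCCCc2ccccc2)C[C@@]2(C)OC(=O)C[C@H]2OO1 | target

**Step count and risks**

Total step count: 10. Longest linear sequence: 9 steps (steps 1–7, 9 and 10; step 8 is a one-step side branch).

The three steps most likely to fail:

Step 4. Dioxygen may add to both faces of the C5 radical, diverting much of the material to the hydroperoxide that cannot close, and cobalt may decompose the secondary hydroperoxide (Kornblum–DeLaMare-type loss to the ketone) before it cyclises. The fallback leaves the radical manifold and builds the same ring by polar chemistry. It sets out from 6, which under Pd(OAc)2/pyridine/O2 (toluene, 80 °C; β-carbon elimination towards the ring-fusion carbon, then β-hydride elimination into conjugation) should open to the keto-butenolide rac-(R)-5-methyl-5-(2-oxopropyl)furan-2(5H)-one F1. Urea–H2O2 with catalytic Sc(OTf)3 in MeOH would convert the ketone into the methoxy hydroperoxy ketal F2. Et2NH in CF3CH2OH would then close the dioxane by intramolecular oxa-Michael addition, which can only give the cis-fused methoxy peroxyketal F3. AllylSiMe3/TiCl4 (CH2Cl2, −78 °C) on F3 comes back to the route at 14.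

Step 6. After ionisation, heterolytic O–O cleavage with a 1,2-shift (Hock/Criegee-type fragmentation) may outrun C–C bond formation, or the allylsilane may attack both faces of the cation. The fallback makes the quaternary peroxide carbon as a tertiary hydroperoxide and closes the ring by conjugate addition. It sets out from 6 and uses the keto-butenolide F1 of the preceding fallback. AllylMgBr/CeCl3 (THF, −78 °C) would add to the ketone to give the tertiary homoallylic alcohol F4. 50% H2O2 with catalytic H2SO4 would exchange OH for OOH to give the tertiary hydroperoxide F5. Et2NH/CF3CH2OH would close the dioxane by oxa-Michael addition and come back at 14, which would have to be separated from its C3 epimer because the hydroperoxide forms without stereocontrol.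

Step 3. The magnesium alkoxide of the strained β-acyloxy cyclobutanol may fragment (Grob-type cleavage that expels the carboxylate), or the Grignard reagent may attack the lactone. The fallback avoids a metal alkoxide. It sets out from 4: Wittig methylenation (Ph3P=CH2, THF, 0 °C) would give the methylidenecyclobutane F6, and Mukaiyama hydration (Mn(dpm)3 cat., PhSiH3, O2, iPrOH) would give the tertiary cyclobutanol, expected mainly as the C6 epimer F7 of 6. F7 gives the same alkoxy-radical chemistry under the conditions of step 4, so the route is rejoined at 9.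

**Further compounds**

F1 | step 4 | rac-(R)-5-methyl-5-(2-oxopropyl)furan-2(5H)-one | CC(=O)C[C@@]1(C)OC(=O)C=C1
F2 | step 4 | rac-(5R)-5-(2-hydroperoxy-2-methoxypropyl)-5-methylfuran-2(5H)-one | COC(C)(OO)C[C@@]1(C)OC(=O)C=C1
F3 | step 4 | rac-(4aR,7aR)-3-methoxy-3,4a-dimethyltetrahydro-3H-furo[3,2-c][1,2]dioxin-6(4H)-one | COC1(C)C[C@@]2(C)OC(=O)C[C@H]2OO1
F4 | step 6 | rac-(5R)-5-(2-hydroxy-2-methylpent-4-en-1-yl)-5-methylfuran-2(5H)-one | C=CCC(C)(O)C[C@@]1(C)OC(=O)C=C1
F5 | step 6 | rac-(5R)-5-(2-hydroperoxy-2-methylpent-4-en-1-yl)-5-methylfuran-2(5H)-one | C=CCC(C)(OO)C[C@@]1(C)OC(=O)C=C1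
F6 | step 3 | rac-(1R,5S)-1-methyl-6-methylidene-2-oxabicyclo[3.2.0]heptan-3-one | C=C1C[C@@]2(C)OC(=O)C[C@H]21
F7 | step 3 | rac-(1R,5S,6R)-6-hydroxy-1,6-dimethyl-2-oxabicyclo[3.2.0]heptan-3-one | C[C@@]1(O)C[C@@]2(C)OC(=O)C[C@H]21
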